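## Retrosynthetic overview

1. The target is read as an oxa-Diels–Alder adduct of two C15 units. Its 3,4-dihydro-2H-pyran ring (O1', spiro C2' = lactone C11, C3' = C13, C4', C5', C6') has the enol ether O1'–C6'H=C5' carrying the cyclohexane, and C2' sits α to the lactone C12=O. This is the pattern of an acrolein-type [4+2] dimer, so cutting O1'–C11 and C13–C4' gives the 2-substituted acrolein 15 and the α-methylene-γ-lactone 19.
2. Enal 15 (elemane half, antipodal to the (−)-β-elemene series) keeps the cyclohexane of (S)-carvone. A temporary ring A (chiral-imine Michael addition, Robinson annulation, Li/NH3) sets the quaternary carbon and its neighbour. It is then cut open (silyl enol ether ozonolysis) to an acetyl and a propanoic acid arm, which become isopropenyl and vinyl.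
3. Lactone 19 (5-epi-isoalantolactone, cis-fused decalin) comes from isoalantolactone by excision of C15, epimerisation of the C4 ketone at C5 and re-methylenation.
4. Ring order: carvone cyclohexane (bought) → temporary ring A (made, then cleaved); decalin and lactone of 19 (bought, C5 inverted); the dihydropyran is closed last, in the convergent step.

Key step: step 13

Assumption: the C2 epimers of 2 and the C=N isomers of 5 and 6 converge in step 2, so 2 is used as the mixture; in step 11 the position of the equilibrium is predicted from conformational analysis and recovered 17 is recycled.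

## Route

Step 1
Reactants: 1 (S)-(+)-carvone
Product: 2 (2S,5S)-2-methyl-5-(prop-1-en-2-yl)cyclohexan-1-one (dihydrocarvone, used together with its C2 epimer)
Conditions: Zn dust, KOH, EtOH–H2O, reflux
Reagents that add atoms: none
Why: Dissolving-metal conjugate reduction of the enone C=C leaves the isolated isopropenyl group and the C5 stereocentre (S, from the chiral pool) untouched.

Step 2
Reactants: 2 dihydrocarvone; 3 (S)-1-phenylethylamine; 4 ethyl vinyl ketone
Product: 7 (2R,5S)-2-methyl-2-(3-oxopentyl)-5-(prop-1-en-2-yl)cyclohexan-1-one, via ketimine 5 (not isolated), via Michael adduct ketimine 6 (not isolated)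
Conditions: 3, TsOH (cat.), PhMe, reflux (−H2O); then 4, THF, 40 °C; then 10% aq. AcOH, rt
Reagents that add atoms: water O
Why: Asymmetric Michael addition of a chiral imine through its more substituted secondary enamine tautomer (aza-ene-like chair transition state); the (S)-1-phenylethyl group should direct the enone to the face of C2 anti to the C5 isopropenyl group and so set the quaternary centre (2R), as in the known route to α-cyperone in the antipodal series.

Step 3
Reactants: 7 diketone
Product: 8 (4aR,7S)-1,4a-dimethyl-7-(prop-1-en-2-yl)-4,4a,5,6,7,8-hexahydronaphthalen-2(3H)-one (ent-α-cyperone)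
Conditions: NaOMe, MeOH, rt to 60 °C
Reagents that add atoms: none
Why: Intramolecular aldol condensation (second half of a Robinson annulation) closes the temporary ring A without touching a stereocentre.

Step 4
Reactants: 8 ent-α-cyperone
Product: 10 trimethyl{[(4aR,7S,8aS)-1,4a-dimethyl-7-(prop-1-en-2-yl)-3,4,4a,5,6,7,8,8a-octahydronaphthalen-2-yl]oxy}silane, via lithium enolate 9 (not isolated)
Conditions: Li, NH3(l)–THF, t-BuOH (1 equiv), −78 °C; evaporate NH3; then TMSCl, Et3N, THF, 0 °C
Reagents that add atoms: chlorotrimethylsilane C[Si](C)(C)Cl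
Why: Dissolving-metal (Birch-type) enone reduction protonates the ring-fusion carbon axially, giving the trans-fused junction (new C–H anti to the angular methyl), and the regiodefined enolate is trapped on oxygen.

Step 5
Reactants: 10 silyl enol ether
Product: 11 3-[(1R,2S,4S)-2-acetyl-1-methyl-4-(prop-1-en-2-yl)cyclohexyl]propanoic acid
Conditions: O3 (1 equiv, Sudan Red 7B endpoint), CH2Cl2–MeOH, −78 °C; then Me2S; aq. work-up
Reagents that add atoms: ozone [O-][O+]=O
Why: Ozonolysis of the electron-rich silyl enol ether, which should react far faster than the 1,1-disubstituted isopropenyl group, cleaves ring A into the methyl ketone and (via the silyl ester) the carboxylic acid; no stereocentre is affected.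

Step 6
Reactants: 11 keto acid
Product: 12 1-[(1S,2R,5S)-2-ethenyl-2-methyl-5-(prop-1-en-2-yl)cyclohexyl]ethan-1-one
Conditions: Pb(OAc)4, Cu(OAc)2 (cat.), pyridine, PhH, 80 °C
Reagents that add atoms: none
Why: Kochi oxidative decarboxylation: the primary alkyl radical from the lead carboxylate is oxidised by divalent copper to the terminal alkene, which puts the vinyl group on the quaternary carbon.

Step 7
Reactants: 12 vinyl ketone
Product: 13 1-[(1S,2R,5S)-2-ethenyl-5-(3-hydroxyprop-1-en-2-yl)-2-methylcyclohexyl]ethan-1-one
Conditions: SeO2 (cat.), t-BuOOH, CH2Cl2, 0 °C to rt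
Reagents that add atoms: selenium dioxide O=[Se]=O (catalytic oxygen carrier); tert-butyl hydroperoxide CC(C)(C)OO
Why: Selenium dioxide allylic oxidation (ene reaction, then 2,3-sigmatropic shift) should hydroxylate the methyl of the only isopropenyl group present, since the vinyl group has no allylic hydrogen and the ketone is inert under these mild conditions.

Step 8
Reactants: 13 hydroxy ketone
Product: 14 2-[(1S,3R,4R)-4-ethenyl-4-methyl-3-(prop-1-en-2-yl)cyclohexyl]prop-2-en-1-ol
Conditions: Ph3PCH3Br, KOtBu (3 equiv each), THF, 0 °C to reflux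
Reagents that add atoms: methyltriphenylphosphonium bromide C[P+](c1ccccc1)(c1ccccc1)c1ccccc1.[Br-]
Why: Wittig methylenation of the methyl ketone (excess ylide, the alkoxide is a spectator) makes the second isopropenyl group; the centre α to the ketone was set in step 4 and is already in its more stable equatorial configuration.

Step 9
Reactants: 14 dienol
Product: 15 2-[(1S,3R,4R)-4-ethenyl-4-methyl-3-(prop-1-en-2-yl)cyclohexyl]prop-2-enal (ent-β-elemenal)
Conditions: MnO2, CH2Cl2, rt
Reagents that add atoms: none
Why: Manganese dioxide oxidises only the allylic primary alcohol, giving the 2-substituted acrolein without touching the other alkenes.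

Step 10
Reactants: 16 isoalantolactone
Product: 17 (5αH)-15-nor-4-oxoeudesm-11(13)-en-12,8β-olide (trans-fused nor-ketone)
Conditions: O3 (1 equiv, Sudan Red 7B endpoint), CH2Cl2–MeOH, −78 °C; then Me2S
Reagents that add atoms: ozone [O-][O+]=O
Why: Chemoselective ozonolysis: the electron-rich C4=C15 methylidene should be cleaved much faster than the electron-poor lactone-conjugated methylidene; no stereocentre changes.

Step 11
Reactants: 17 trans-fused nor-ketone
Product: 18 (5βH)-15-nor-4-oxoeudesm-11(13)-en-12,8β-olide (cis-fused nor-ketone)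
Conditions: TsOH·H2O (cat.), PhH, 60 °C; chromatography, recovered 17 re-subjected
Reagents that add atoms: none
Why: Acid-catalysed keto–enol epimerisation at C5; the cis-fused ketone can flip ring B and so lose the 1,3-diaxial clash between the axial C8–O bond and the C10 methyl that the rigid trans isomer must keep, so the equilibrium should favour 18.

Step 12
Reactants: 18 cis-fused nor-ketone
Product: 19 5-epi-isoalantolactone, (3aR,4aR,8aR,9aR)-8a-methyl-3,5-dimethylidenedecahydronaphtho[2,3-b]furan-2-one
Conditions: Zn, CH2Br2, TiCl4, THF–CH2Cl2, 0 °C to rt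
Reagents that add atoms: dibromomethane BrCBr
Why: Takai–Lombardo methylenation is non-basic, so the epimerisable C5 centre should be retained, and it is selective for the ketone over the lactone and its conjugated alkene.

Step 13
Reactants: 15 ent-β-elemenal; 19 5-epi-isoalantolactone
Product: 20 target CNP0353330.1, the (11R)-spiro adduct in which C11 of the (5βH)-eudesm-4(15)-en-12,8β-olide is C2' of a 3',4'-dihydro-2'H-pyran bearing the (1S,3R,4R)-4-ethenyl-4-methyl-3-(prop-1-en-2-yl)cyclohexyl group at C5', ring oxygen syn to H-7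
Conditions: 19 (3 equiv), 15 added slowly, BHT (cat.), PhMe (high concentration), 120 °C, sealed tube; excess 19 recovered
Reagents that add atoms: none
Why: Thermal oxa-Diels–Alder reaction of the acrolein-dimerisation type: the s-cis 1-oxadiene O=CH–C(R)=CH2 of 15 adds across the lactone-conjugated C11=C13 methylidene of 19 in a concerted, asynchronous [4+2] in which the two CH2 termini bond first and the aldehyde oxygen closes onto C11, the terminus stabilised by the lactone carbonyl. The closest known reactions are the thermal dimerisation of acrolein and methacrolein, the addition of enals to methacrylates, and the dimerisation of α-methylene carbonyl sesquiterpenoids to spiro-dihydropyrans. The one new ring, the 3,4-dihydro-2H-pyran, is closed by intermolecular [4+2] cycloaddition, both σ-bonds forming suprafacially on one face of the dienophile. The only new stereocentre, spiro C11, is set by the cis-fused lactone of 19: the oxadiene should approach the convex face of the methylidene, syn to H-7 and H-8 and anti to C-6 and C-9 of ring B, which places the ring oxygen on that face as the target requires. The step needs regioselectivity (oxygen to C11, secured by the carbonyl-bearing terminus), site selectivity (of the five C=C bonds only the conjugated methylidene should react with an electron-poor oxadiene at this temperature) and cross- over homo-dimerisation of 15 (secured by excess 19 and slow addition of 15). No existing stereocentre of either partner is touched.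

## Compound list

1 | (S)-(+)-carvone, (5S)-2-methyl-5-(prop-1-en-2-yl)cyclohex-2-en-1-one | CC1=CC[C@@H](CC1=O)C(C)=C | starting material
2 | (2S,5S)-2-methyl-5-(prop-1-en-2-yl)cyclohexan-1-one (dihydrocarvone, with its C2 epimer) | C[C@H]1CC[C@@H](CC1=O)C(C)=C | intermediate
3 | (S)-1-phenylethylamine | C[C@H](N)c1ccccc1 | starting material
4 | ethyl vinyl ketone (pent-1-en-3-one) | CCC(=O)C=C | starting material
5 | ketimine of 2 with 3, (1S)-N-[(2S,5S)-2-methyl-5-(prop-1-en-2-yl)cyclohexylidene]-1-phenylethanamine (C=N isomers, in equilibrium with the enamine) | C[C@H]1CC[C@@H](CC1=N[C@@H](C)c1ccccc1)C(C)=C | intermediate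
6 | Michael adduct ketimine, 1-[(1R,4S)-1-methyl-2-{[(1S)-1-phenylethyl]imino}-4-(prop-1-en-2-yl)cyclohexyl]pentan-3-one | C[C@]1(CCC(=O)CC)CC[C@@H](CC1=N[C@@H](C)c1ccccc1)C(C)=C | intermediate
7 | (2R,5S)-2-methyl-2-(3-oxopentyl)-5-(prop-1-en-2-yl)cyclohexan-1-one | C[C@]1(CCC(=O)CC)CC[C@@H](CC1=O)C(C)=C | intermediate
8 | ent-α-cyperone, (4aR,7S)-1,4a-dimethyl-7-(prop-1-en-2-yl)-4,4a,5,6,7,8-hexahydronaphthalen-2(3H)-one | CC1=C2C[C@H](CC[C@]2(C)CCC1=O)C(C)=C | intermediate
9 | lithium (4aR,7S,8aS)-1,4a-dimethyl-7-(prop-1-en-2-yl)-3,4,4a,5,6,7,8,8a-octahydronaphthalen-2-olate | [Li+].CC1=C([O-])CC[C@@]2(C)CC[C@@H](C[C@H]12)C(C)=C | intermediate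
10 | trimethyl{[(4aR,7S,8aS)-1,4a-dimethyl-7-(prop-1-en-2-yl)-3,4,4a,5,6,7,8,8a-octahydronaphthalen-2-yl]oxy}silane (trans-fused) | CC1=C(O[Si](C)(C)C)CC[C@@]2(C)CC[C@@H](C[C@H]12)C(C)=C | intermediate
11 | 3-[(1R,2S,4S)-2-acetyl-1-methyl-4-(prop-1-en-2-yl)cyclohexyl]propanoic acid | CC(=O)[C@H]1C[C@H](CC[C@]1(C)CCC(=O)O)C(C)=C | intermediate
12 | 1-[(1S,2R,5S)-2-ethenyl-2-methyl-5-(prop-1-en-2-yl)cyclohexyl]ethan-1-one | CC(=O)[C@H]1C[C@H](CC[C@]1(C)C=C)C(C)=C | intermediate
13 | 1-[(1S,2R,5S)-2-ethenyl-5-(3-hydroxyprop-1-en-2-yl)-2-methylcyclohexyl]ethan-1-one | CC(=O)[C@H]1C[C@H](CC[C@]1(C)C=C)C(=C)CO | intermediate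
14 | 2-[(1S,3R,4R)-4-ethenyl-4-methyl-3-(prop-1-en-2-yl)cyclohexyl]prop-2-en-1-ol | CC(=C)[C@H]1C[C@H](CC[C@]1(C)C=C)C(=C)CO | intermediate
15 | ent-β-elemenal, 2-[(1S,3R,4R)-4-ethenyl-4-methyl-3-(prop-1-en-2-yl)cyclohexyl]prop-2-enal | CC(=C)[C@H]1C[C@H](CC[C@]1(C)C=C)C(=C)C=O | intermediate
16 | isoalantolactone, (3aR,4aS,8aR,9aR)-8a-methyl-3,5-dimethylidenedecahydronaphtho[2,3-b]furan-2-one | C=C1CCC[C@]2(C)C[C@H]3OC(=O)C(=C)[C@H]3C[C@@H]12 | starting material
17 | (5αH)-15-nor-4-oxoeudesm-11(13)-en-12,8β-olide (trans-fused) | O=C1CCC[C@]2(C)C[C@H]3OC(=O)C(=C)[C@H]3C[C@@H]12 | intermediate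
18 | (5βH)-15-nor-4-oxoeudesm-11(13)-en-12,8β-olide (cis-fused) | O=C1CCC[C@]2(C)C[C@H]3OC(=O)C(=C)[C@H]3C[C@H]12 | intermediate
19 | 5-epi-isoalantolactone, (3aR,4aR,8aR,9aR)-8a-methyl-3,5-dimethylidenedecahydronaphtho[2,3-b]furan-2-one | C=C1CCC[C@]2(C)C[C@H]3OC(=O)C(=C)[C@H]3C[C@H]12 | intermediate
20 | CNP0353330.1, (11R)-spiro[dihydropyran–eudesmanolide] adduct as described in step 13 | C=C[C@@]1(C)CC[C@H](C2=CO[C@@]3(CC2)C(=O)O[C@@H]2C[C@@]4(C)CCCC(=C)[C@H]4C[C@@H]23)C[C@@H]1C(=C)C | target

## Summary and risks

Total step count: 13. Longest linear sequence: 10 steps (steps 1–9, then step 13).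

Steps most likely to fail:

1. Step 13. Homo-dimerisation of enal 15 by the same oxa-Diels–Alder pathway, or insufficient facial selectivity at the lactone methylidene, could outrun the cross-reaction. The fallback is stepwise and sets out from 15 and 19. Conjugate addition of benzeneselenol (PhSeSePh, NaBH4, EtOH) to 15 should give the β-selanyl aldehyde F1, which is protected (HC(OMe)3, PPTS, MeOH) as the dimethyl acetal F2. Giese addition of the primary radical from F2 (Bu3SnH, AIBN, PhH, 80 °C) to the methylidene of 19 should give the saturated lactone adduct F3. Enolisation of F3 (LDA, THF, −78 °C) and Davis oxaziridine oxidation from the convex face should give the 11-hydroxy lactone F4 with oxygen syn to H-7. Acid (CSA, PhMe, 110 °C, 4 Å sieves) should then close the cyclic acetal and eliminate methanol to the enol ether, coming back to the route at compound 20.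

2. Step 11. The epimerisation equilibrium may lie less far on the cis side than predicted, or the two ketones may be hard to separate. The fallback sets out from 16 and inverts C5 kinetically. Acid isomerisation (TsOH, PhH, reflux) should give alloalantolactone F5. A Schenck ene reaction with singlet oxygen (O2, tetraphenylporphyrin, hν, CH2Cl2) from the α-face should give the 5α-hydroperoxide F6, reduced in the same flask (PPh3) to telekin F7. Formylation (acetic formic anhydride, pyridine, DMAP) should give telekin formate F8. Tsuji-type formate hydrogenolysis (Pd(OAc)2, PBu3, dioxane, rt to 60 °C) follows: zerovalent palladium ionises anti to the 5α-formate and delivers hydride from its own β-face to the more substituted allyl terminus C5, with loss of CO2. This comes back to the route at compound 19.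

3. Step 5. Over-oxidation, that is ozone also cleaving the isopropenyl group, would destroy the C7 side chain. The fallback sets out from 10. Rubottom oxidation (mCPBA, NaHCO3, CH2Cl2, 0 °C; then aqueous acid), which is far more selective for the enol ether, should give the α-hydroxy ketone F9. Glycol-type cleavage (NaIO4, THF–H2O) then opens ring A and comes back to the route at compound 11.

## Further compounds

F1 | step 13 | 2-[(1S,3R,4R)-4-ethenyl-4-methyl-3-(prop-1-en-2-yl)cyclohexyl]-3-(phenylselanyl)propanal (C2 epimers) | CC(=C)[C@H]1C[C@H](CC[C@]1(C)C=C)C(C[Se]c1ccccc1)C=O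
F2 | step 13 | {3,3-dimethoxy-2-[(1S,3R,4R)-4-ethenyl-4-methyl-3-(prop-1-en-2-yl)cyclohexyl]propyl}(phenyl)selane | CC(=C)[C@H]1C[C@H](CC[C@]1(C)C=C)C(C[Se]c1ccccc1)C(OC)OC
F3 | step 13 | (5βH)-13-{3,3-dimethoxy-2-[(1S,3R,4R)-4-ethenyl-4-methyl-3-(prop-1-en-2-yl)cyclohexyl]propyl}eudesm-4(15)-en-12,8β-olide (C11 epimers) | C=C1CCC[C@]2(C)C[C@H]3OC(=O)C(CCC(C(OC)OC)[C@H]4CC[C@](C)(C=C)[C@H](C4)C(C)=C)[C@H]3C[C@H]12
F4 | step 13 | 11-hydroxy derivative of F3 (11-OH syn to H-7) | C=C1CCC[C@]2(C)C[C@H]3OC(=O)[C@@](O)(CCC(C(OC)OC)[C@H]4CC[C@](C)(C=C)[C@H](C4)C(C)=C)[C@H]3C[C@H]12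
F5 | step 11 | alloalantolactone, eudesma-4,11(13)-dien-12,8β-olide | CC1=C2C[C@H]3[C@@H](C[C@@]2(C)CCC1)OC(=O)C3=C
F6 | step 11 | 5α-hydroperoxyisoalantolactone | C=C1CCC[C@]2(C)C[C@H]3OC(=O)C(=C)[C@H]3C[C@@]12OO
F7 | step 11 | telekin, 5α-hydroxyisoalantolactone | C=C1CCC[C@]2(C)C[C@H]3OC(=O)C(=C)[C@H]3C[C@@]12O
F8 | step 11 | telekin 5-O-formate | C=C1CCC[C@]2(C)C[C@H]3OC(=O)C(=C)[C@H]3C[C@@]12OC=O
F9 | step 5 | (4aR,7S,8aS)-1-hydroxy-1,4a-dimethyl-7-(prop-1-en-2-yl)octahydronaphthalen-2(1H)-one (hydroxyl anti to the angular methyl) | C[C@]1(O)C(=O)CC[C@@]2(C)CC[C@@H](C[C@H]12)C(C)=C
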